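**Retrosynthetic overview**
- Feature: the target is two identical 3-hydroxy-4,4,6,6-tetramethylcyclohex-2-ene-1,5-dione rings (ring A, ring B) on one CH(isobutyl) carbon. In each ring (a = carbon bonded to the methine, b = enol carbon, c = C(CH3)2 next to b, d = ketone carbon between the two C(CH3)2, e = second C(CH3)2, f = ketone carbon bonded to a) the unit d–e–f is a dimethylmalonyl 1,3-dielectrophile without α-hydrogen, and a–b–c is the α-carbon, carbonyl carbon and α′-carbon of an isopropyl ketone, a 1,3-dinucleophile.
- Key disconnection: the c–d and f–a bonds of both rings at once, a double [3+3] annulation of an acyclic bis(enol silane) with two molecules of dimethylmalonyl dichloride. Rings A and B form together in the last step; no ring exists before it.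
- The bis(enol silane) is regiodefined (enol double bond from b to the C(CH3)2 carbon c). It comes from 1,4-hydrosilylation of a bis(isopropenyl ketone), i.e. the ketone held one oxidation level higher; the key step removes the silyl groups again.
- The bis(isopropenyl ketone) comes from 3-isobutylglutaric acid through its bis-Weinreb amide. The glutarate chain supplies atoms a and b of both rings and the methine with its isobutyl group.

Key step: step 4

Assumption: the target is treated as the bis-enol tautomer drawn; it has no stereocentre because the methine carbon carries two identical rings, and 3-isobutylglutaric acid, dimethylmalonyl dichloride and the reagents are taken as commercial.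

Step 1
Reactants: 1 3-(2-methylpropyl)pentanedioic acid (3-isobutylglutaric acid)
Product: 3 bis-Weinreb amide N1,N5-dimethoxy-N1,N5-dimethyl-3-(2-methylpropyl)pentanediamide, via diacid dichloride 2 (not isolated)
Conditions: (COCl)2 (3 equiv), DMF (cat.), CH2Cl2, 0 °C → rt; evaporate; MeNH(OMe)·HCl (2.5 equiv), Et3N (6 equiv), CH2Cl2, 0 °C → rt
Reagents that add atoms: oxalyl chloride, O=C(Cl)C(=O)Cl (the chlorine atoms of 2); N,O-dimethylhydroxylamine hydrochloride, CNOC.Cl
Why: Vilsmeier-type acid chloride formation followed by nucleophilic acyl substitution with the hydroxylamine (Schotten–Baumann-type amidation); the excess of oxalyl chloride should keep the 3-substituted glutaric acid from resting as its cyclic anhydride, and no stereocentre is involved.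

Step 2
Reactants: 3 N1,N5-dimethoxy-N1,N5-dimethyl-3-(2-methylpropyl)pentanediamide
Product: 4 2,8-dimethyl-5-(2-methylpropyl)nona-1,8-diene-3,7-dione (bis(isopropenyl ketone))
Conditions: CH2=C(CH3)MgBr (2.6 equiv), THF, −20 → 0 °C; inverse quench into cold 1 M HCl
Reagents that add atoms: isopropenylmagnesium bromide (prop-1-en-2-ylmagnesium bromide), CC(=C)[Mg]Br
Why: Weinreb ketone synthesis, in which the five-membered magnesium chelate of each tetrahedral adduct should survive until the acidic quench so that each amide takes up exactly one alkenyl group, and an sp2 Grignard reagent cannot reduce the amide by β-hydride transfer.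

Step 3
Reactants: 4 2,8-dimethyl-5-(2-methylpropyl)nona-1,8-diene-3,7-dione
Product: 5 2,8-dimethyl-5-(2-methylpropyl)-3,7-bis(triethylsilyloxy)nona-2,7-diene (bis(enol silane))
Conditions: Et3SiH (2.3 equiv), RhCl(PPh3)3 (1 mol %), toluene, 50 °C; filtration through basic alumina
Reagents that add atoms: triethylsilane, CC[SiH](CC)CC
Why: Rhodium-catalysed 1,4-hydrosilylation of an α,β-unsaturated ketone with a monohydrosilane should place silicon on oxygen and hydrogen on the terminal CH2, giving the fully substituted enol silane regiospecifically; the new olefinic carbon carries two methyl groups, so there is no double-bond isomer and no stereocentre.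

Step 4
Reactants: 5 2,8-dimethyl-5-(2-methylpropyl)-3,7-bis(triethylsilyloxy)nona-2,7-diene; 6 2,2-dimethylpropanedioyl dichloride (dimethylmalonyl dichloride)
Product: 8 Watsonianone A, via titanium-bound bis(acyl chloride) 7 (not isolated)
Conditions: 6 (2.4 equiv), TiCl4 (4.4 equiv), CH2Cl2, −78 °C, 5 added slowly, then −20 °C; Bu3N (6 equiv), −45 °C → rt; 1 M HCl
Reagents that add atoms: none
Why: Proposed new method: on each arm the TiCl4-activated acyl chloride of 6 is attacked by the fully substituted enol silane carbon (Mukaiyama-type C-acylation with loss of Et3SiCl), which forms the c–d bond and leaves the titanium-bound bis(acyl chloride) 7; Bu3N then generates the titanium enolate at the only enolisable position of each arm, the CH2 next to the methine (atom a), which attacks its own pendant acyl chloride to form the f–a bond, and the β-triketone should rest as its titanium enolate until the acidic work-up. The closest known reaction types are the Effenberger cyclisation (an enol silane and a malonyl dichloride give a cyclohexane-1,3,5-trione by acylation at the α and α′ carbons), the ring-forming double Friedel–Crafts acylation with dimethylmalonyl dichloride and the TiCl4/amine-mediated Claisen and Dieckmann condensations of acyl chlorides; what has not been shown is this annulation on an acyclic, fully substituted enol silane, run twice in one molecule. Ring A and ring B each close by a 6-(enolendo)-exo-trig C-acylation. No stereocentre is formed, since the methine carbon ends up with two identical rings. The step needs C- over O-acylation and the order "quaternary carbon first": the silicon/titanium Lewis acid manifold should secure the first, and the regiodefined enol silane secures the second, because no nucleophilic CH2 exists before every arm carries its own acyl chloride, after which a CH2 can reach the acyl chloride of the other arm only through an eight-membered ring. Compound 6 has no α-hydrogen, so ketene formation and self-condensation are excluded, and its second acyl group disfavours decarbonylation of the activated acyl chloride.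

**Compound list**
1 | 3-(2-methylpropyl)pentanedioic acid (3-isobutylglutaric acid) | CC(C)CC(CC(=O)O)CC(=O)O | starting material
2 | 3-(2-methylpropyl)pentanedioyl dichloride | CC(C)CC(CC(=O)Cl)CC(=O)Cl | intermediate
3 | N1,N5-dimethoxy-N1,N5-dimethyl-3-(2-methylpropyl)pentanediamide | CC(C)CC(CC(=O)N(C)OC)CC(=O)N(C)OC | intermediate
4 | 2,8-dimethyl-5-(2-methylpropyl)nona-1,8-diene-3,7-dione | CC(C)CC(CC(=O)C(C)=C)CC(=O)C(C)=C | intermediate
5 | 2,8-dimethyl-5-(2-methylpropyl)-3,7-bis(triethylsilyloxy)nona-2,7-diene | CC(C)CC(CC(O[Si](CC)(CC)CC)=C(C)C)CC(O[Si](CC)(CC)CC)=C(C)C | intermediate
6 | 2,2-dimethylpropanedioyl dichloride (dimethylmalonyl dichloride) | CC(C)(C(=O)Cl)C(=O)Cl | starting material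
7 | 2,2,4,4,10,10,12,12-octamethyl-7-(2-methylpropyl)-3,5,9,11-tetraoxotridecanedioyl dichloride (titanium-bound in the flask) | ClC(=O)C(C)(C)C(=O)C(C)(C)C(=O)CC(CC(C)C)CC(=O)C(C)(C)C(=O)C(C)(C)C(=O)Cl | intermediate
8 | Watsonianone A, 2,2'-(3-methylbutane-1,1-diyl)bis(3-hydroxy-4,4,6,6-tetramethylcyclohex-2-ene-1,5-dione), no stereocentre | CC(C)CC(C1=C(O)C(C)(C)C(=O)C(C)(C)C1=O)C1=C(O)C(C)(C)C(=O)C(C)(C)C1=O | target

**Step count and risks**
Total step count: 4. Longest linear sequence: 4 steps (from 1).

Steps most likely to fail:

1. Step 4 (Proposed new method). The intermolecular acylation at the fully substituted enol carbon may be too slow against the hindered acyl chloride, so that protodesilylation of the enol silane or coupling of one dichloride with two enol silane termini (oligomerisation) takes over; the ring closure may also go through oxygen (enol lactone formation) instead of carbon. Fallback with known chemistry, setting out from 2 (made from 1 as in step 1 and freed of oxalyl chloride) and coming back at 8: commercial methyl 2,2,4-trimethyl-3-oxopentanoate is deprotonated at its only enolisable carbon with LiN(iPr)2 in THF at −78 °C to lithium 5-methoxy-2,4,4-trimethyl-5-oxopent-2-en-3-olate F1. This enolate is C-acylated by both acyl chloride groups of 2 to give the bis(diketo ester) dimethyl 2,2,4,4,10,10,12,12-octamethyl-7-(2-methylpropyl)-3,5,9,11-tetraoxotridecanedioate F2. NaOMe in MeOH at reflux should then close both rings by Dieckmann condensation of each CH2 enolate onto its terminal ester, and acidification gives 8. The two ring bonds are thus made in separate steps (enolate C-acylation by an acyl chloride, then Dieckmann closure).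

2. Step 3. 1,2-Hydrosilylation of the carbonyl groups may compete with the 1,4-addition, and the enol silane may be hydrolysed during isolation. Fallback setting out from 4 and coming back at 5: conjugate hydride addition with LiBH(sBu)3 (2.1 equiv) in THF at −78 °C should give dilithium 2,8-dimethyl-5-(2-methylpropyl)nona-2,7-diene-3,7-bis(olate) F3, which is O-silylated in the same flask with Et3SiCl/Et3N to give 5, used crude in step 4.

3. Step 2. The liberated N,O-dimethylhydroxylamine or excess Grignard reagent may add in conjugate fashion to the α-methylene ketone released on quench, and the bis-enone may oligomerise. Fallback setting out from 2 and coming back at 4: Negishi acylation of the diacid dichloride with CH2=C(CH3)ZnBr and Pd(PPh3)4 (cat.) in THF at 0 °C → rt should give 4 directly with no amine nucleophile present; this fallback makes no new compound (F0).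

**Further compounds**
F1 | step 4 | lithium 5-methoxy-2,4,4-trimethyl-5-oxopent-2-en-3-olate | CC(C)=C(O[Li])C(C)(C)C(=O)OC
F2 | step 4 | dimethyl 2,2,4,4,10,10,12,12-octamethyl-7-(2-methylpropyl)-3,5,9,11-tetraoxotridecanedioate | COC(=O)C(C)(C)C(=O)C(C)(C)C(=O)CC(CC(C)C)CC(=O)C(C)(C)C(=O)C(C)(C)C(=O)OC
F3 | step 3 | dilithium 2,8-dimethyl-5-(2-methylpropyl)nona-2,7-diene-3,7-bis(olate) | [Li]OC(CC(CC(C)C)CC(O[Li])=C(C)C)=C(C)C
F0 | step 2 | none | none
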